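**Retrosynthetic overview**
1. Target ← C14 aldehyde ← ten-membered carbocycle closed last by ring-closing metathesis at C1=C10; C2–C3 bond by γ-chloroallylboration of a C3 enal, C9–C10 bond by chelation-controlled alkenyl addition to a C9 aldehyde.
2. All of this is built on an α-methylene-γ-lactone core (C3–C9, C11–C13) whose two ring bonds, C11–C7 and O–C6, are made together by a manganese-mediated oxidative radical/cation annulation of a hydrogen malonate across C6=C7.
3. Enabling feature: C6=C7 is the terminal double bond of the (4Z,6E)-diene C4=C5–C6=C7, so attack at C7 leaves an allyl system over C6–C5–C4 that the acid closes at C6; the C9 oxygen sits three atoms from C7 and carries the malonate as a six-membered tether, with C8 as the only stereocentre of the precursor.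
4. Ring order: γ-lactone (with a temporary δ-lactone) → 4,5-oxirane → 2,3-oxirane → ten-membered ring.
5. Stereochemistry: C8 by asymmetric Pd catalysis; C7 and C6 relayed from C8 in the key step; C9 by chelation; C3/C2 by reagent control; C4/C5 directed by the C3 hydroxyl; epoxyangelate by Sharpless epoxidation.

Key step: step 6

Remark: labels C1–C15 on intermediates are the germacrane positions of the target (C1–C10 ring, C11–C13 lactone carbons, C14 carboxyl, C15 methyl); DMPM = 3,4-dimethoxybenzyl, PMB = 4-methoxybenzyl, TBDPS = tert-butyldiphenylsilyl.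
Assumption: the (R,R)-ligand in step 3 is taken to give the S ether, and the borane from (+)-Ipc2BOMe in step 19 to add to the aldehyde face that leads to the target C3 configuration; the antipodal ligand or borane is used if the sense of induction is the opposite.

**Route**

Step 1
Reactants: 1 prop-2-yn-1-ol
Product: 3 (Z)-3-iodo-2-methylprop-2-en-1-ol, via alkenylmagnesium alkoxide 2 (not isolated)
Conditions: MeMgBr (2.5 equiv), CuI (10 mol%), THF, −10 °C → rt; then I2, −10 °C
Reagents that add atoms: methylmagnesium bromide, C[Mg]Br; iodine, II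
Why: Copper-catalysed anti-carbomagnesiation of the propargylic alkoxide places Mg on the terminal carbon cis to CH2O through a five-membered chelate, so iodinolysis should give the Z iodide carrying the future C15 methyl.

Step 2
Reactants: 3 (Z)-3-iodo-2-methylprop-2-en-1-ol
Product: 4 (Z)-tert-butyl[(3-iodo-2-methylprop-2-en-1-yl)oxy]diphenylsilane
Conditions: TBDPSCl, imidazole, CH2Cl2, rt
Reagents that add atoms: tert-butyldiphenylsilyl chloride, CC(C)(C)[Si](Cl)(c1ccccc1)c1ccccc1
Why: Standard silylation of a primary alcohol; the TBDPS ether is chosen to survive AcOH in step 6.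

Step 3
Reactants: 5 2-vinyloxirane (racemic); 6 (3,4-dimethoxyphenyl)methanol
Product: 7 (S)-2-[(3,4-dimethoxybenzyl)oxy]but-3-en-1-ol
Conditions: Pd2(dba)3·CHCl3 (1 mol%), (R,R)-DACH-phenyl bis(2-diphenylphosphinobenzamide) ligand (3 mol%), BEt3 (1 mol%), CH2Cl2, rt
Reagents that add atoms: none
Why: Dynamic kinetic asymmetric allylic etherification of the vinyl epoxide through the π-allyl complex of divalent palladium, the borane delivering the alcohol to the branched terminus; the ligand sets the carbon that becomes C8.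

Step 4
Reactants: 7 (S)-2-[(3,4-dimethoxybenzyl)oxy]but-3-en-1-ol; 4 Z-iodide TBDPS ether
Product: 8 (2S,3E,5Z)-7-[(tert-butyldiphenylsilyl)oxy]-2-[(3,4-dimethoxybenzyl)oxy]-6-methylhepta-3,5-dien-1-ol
Conditions: Pd(OAc)2 (5 mol%), Ag2CO3 (1.1 equiv), DMF, 50 °C, dark
Reagents that add atoms: none
Why: Silver-promoted Heck coupling: carbopalladation at the CH2 terminus and β-hydride elimination toward conjugation should give the E C6=C7 bond with retention of the Z C4=C5 geometry of the iodide.

Step 5
Reactants: 8 dienol; 9 Meldrum's acid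
Product: 10 hydrogen malonate of 8 at O9
Conditions: toluene, 85 °C
Reagents that add atoms: none
Why: Thermal acyl transfer from Meldrum's acid to a primary alcohol is the standard route to malonic half esters, with loss of acetone.

Step 6
Reactants: 10 hydrogen malonate
Product: 11 cis-fused bis-lactone (γ-lactone C12–O–C6 and δ-lactone through O9 sharing C11–C7; H6/H7 trans; 8-O-DMPM; Z C4=C5; 3-O-TBDPS)
Conditions: Mn(OAc)3·2H2O (2.2 equiv), KOAc (2 equiv), degassed AcOH (0.02 M), 30 °C
Reagents that add atoms: none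
Why: Proposed new method: Mn(OAc)3 enolises and oxidises the hydrogen malonate to the C11 malonyl radical, which cyclises 6-exo-trig onto C7, the near terminus of the diene, through the temporary ester tether (δ-lactone ring), and the C6–C5–C4 allyl radical is oxidised by the second equivalent of trivalent manganese to the allyl cation, which the free carboxyl captures at C6 in a 5-exo closure (γ-lactone ring), so that C11–C7 and O–C6 form in one operation. The closest known reactions are the Mn(OAc)3 carbolactonisation of 1,3-dienes with malonic or cyanoacetic acid and the Mn(OAc)3 oxidative cyclisation of unsaturated malonates, of which this is the ester-tethered intramolecular combination. C7 should be set by C8 through a chair transition state with the 8-alkoxy group and the diene both equatorial (8-O and C6 trans on the tether ring), and C6 by C7 because the alkenyl group takes the convex face of the bicycle (H6/H7 trans); C11 is set as the cis ring fusion but is lost later when it becomes sp2. The step needs attack at C7 rather than C6 (only exo attack on the diene gives an allyl radical), closure at C6 rather than C4 (five- versus seven-membered ring), retention of the Z C4=C5 geometry (s-trans diene, configurationally stable allyl intermediate trapped intramolecularly) and no over-oxidation at C11 (oxidant held near two equivalents).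

Step 7
Reactants: 11 bis-lactone
Product: 13 α-methylene-γ-lactone with free C9 hydroxyl, via α-carboxy lactone 12 (not isolated)
Conditions: LiOH (1.2 equiv), THF/H2O, 0 °C; 1 M HCl to pH 3, EtOAc extraction; then (CH2O)n, Et2NH, EtOAc, 60 °C
Reagents that add atoms: paraformaldehyde (as formaldehyde), C=O
Why: Hydroxide should open the more reactive δ-lactone and the resulting carboxylate shields the γ-lactone, after which the decarboxylative Mannich methylenation of the α-carboxy lactone removes the tether carbon as CO2 and installs C13.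

Step 8
Reactants: 13 α-methylene lactone alcohol
Product: 14 C9 aldehyde
Conditions: Dess–Martin periodinane, NaHCO3, CH2Cl2, 0 °C → rt
Reagents that add atoms: none
Why: Buffered Dess–Martin oxidation of a primary alcohol should leave the α-alkoxy stereocentre C8 and the methylene lactone untouched.

Step 9
Reactants: 15 2,3-dibromopropene; 16 (4-methoxyphenyl)methanol
Product: 17 2-bromo-3-[(4-methoxybenzyl)oxy]prop-1-ene
Conditions: NaH, THF, 0 °C → rt
Reagents that add atoms: none
Why: Williamson ether synthesis at the allylic bromide; the vinylic bromide is inert.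

Step 10
Reactants: 14 C9 aldehyde; 17 2-bromoallyl PMB ether
Product: 20 C9 secondary alcohol (8,9-syn; C10 as 1,1-disubstituted olefin bearing C14H2OPMB), via alkenyllithium 18 (not isolated), via alkenylmagnesium bromide 19 (not isolated)
Conditions: 17, t-BuLi (2.0 equiv), Et2O, −78 °C; MgBr2·OEt2; then 14, CH2Cl2, −78 °C
Reagents that add atoms: none
Why: The alkenyl Grignard reagent should add under chelation control (magnesium bridging the carbonyl and the 8-benzyloxy oxygen, attack anti to C7) to give the 8,9-syn alcohol, the aldehyde reacting far faster at −78 °C than the lactone or its methylene group.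

Step 11
Reactants: 20 C9 alcohol
Product: 21 C9 acetate
Conditions: Ac2O, pyridine, DMAP (cat.), CH2Cl2, 0 °C → rt
Reagents that add atoms: acetic anhydride, CC(=O)OC(C)=O
Why: Standard acetylation installs the 9-O-acetyl group of the target.

Step 12
Reactants: 21 C9 acetate
Product: 22 C8 alcohol
Conditions: DDQ (1.1 equiv), CH2Cl2/pH 7 buffer (10:1), 0 °C
Reagents that add atoms: none
Why: DDQ oxidises the more electron-rich 3,4-dimethoxybenzyl ether much faster than the 4-methoxybenzyl ether, so only the C8 hydroxyl should be freed.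

Step 13
Reactants: 23 angelic acid
Product: 24 (Z)-2-methylbut-2-en-1-ol
Conditions: LiAlH4, Et2O, 0 °C
Reagents that add atoms: none
Why: Hydride reduction of the conjugated acid to the allylic alcohol with retention of the Z olefin.

Step 14
Reactants: 24 (Z)-2-methylbut-2-en-1-ol
Product: 25 [(2S,3R)-2,3-dimethyloxiran-2-yl]methanol
Conditions: Ti(OiPr)4 (10 mol%), L-(+)-diethyl tartrate (12 mol%), t-BuOOH, 4 Å MS, CH2Cl2, −20 °C
Reagents that add atoms: tert-butyl hydroperoxide, CC(C)(C)OO
Why: Sharpless asymmetric epoxidation; the L-tartrate should deliver oxygen to the face that gives the (2S,3R)-epoxy alcohol.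

Step 15
Reactants: 25 epoxy alcohol
Product: 26 (2R,3R)-2,3-dimethyloxirane-2-carboxylic acid
Conditions: TEMPO (20 mol%), PhI(OAc)2 (2.2 equiv), MeCN/H2O, rt
Reagents that add atoms: water, O
Why: Nitroxyl-catalysed oxidation through the aldehyde hydrate gives the acid without opening the epoxide.

Step 16
Reactants: 22 C8 alcohol; 26 epoxy acid
Product: 28 C8 (2R,3R)-epoxyangelate, via mixed anhydride 27 (not isolated)
Conditions: 26, 2,4,6-trichlorobenzoyl chloride, Et3N, THF, rt; then 22, DMAP, toluene, rt → 40 °C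
Reagents that add atoms: none
Why: Yamaguchi esterification suits a hindered secondary alcohol and an α-quaternary acid, and is done on the open chain where C8 is more accessible than in the ring.

Step 17
Reactants: 28 C8 epoxyangelate
Product: 29 C3 allylic alcohol
Conditions: TBAF, AcOH (1:1), THF, 0 °C → rt
Reagents that add atoms: none
Why: Buffered fluoride removes the TBDPS ether without acyl migration, epoxide opening or attack on the methylene lactone.

Step 18
Reactants: 29 C3 allylic alcohol
Product: 30 (Z)-enal (C3 aldehyde)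
Conditions: MnO2, CH2Cl2, rt
Reagents that add atoms: none
Why: MnO2 oxidises the allylic alcohol selectively and neutrally, which should preserve the Z geometry.

Step 19
Reactants: 30 (Z)-enal; 31 allyl chloride
Product: 33 syn chlorohydrin (C3–OH, C2–Cl, C1 vinyl), via (Z)-γ-chloroallyldiisopinocampheylborane 32 (not isolated)
Conditions: 31, LiN(c-C6H11)2, (+)-Ipc2BOMe, Et2O, −95 °C; BF3·OEt2; then 30, −95 °C; ethanolamine work-up
Reagents that add atoms: none
Why: Asymmetric γ-chloroallylboration through a chair transition state: the Z reagent gives the syn chlorohydrin and the isopinocampheyl groups (from (−)-α-pinene) select the aldehyde face, which should set C3 and place chlorine at C2 for cis-epoxide formation.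

Step 20
Reactants: 33 syn chlorohydrin
Product: 34 4,5-epoxy chlorohydrin
Conditions: mCPBA (1.2 equiv), NaHCO3, CH2Cl2, 0 °C
Reagents that add atoms: 3-chloroperbenzoic acid, OOC(=O)c1cccc(Cl)c1
Why: Hydroxyl-directed peracid epoxidation of the Z-trisubstituted allylic alcohol: 1,3-allylic strain holds H3 in the olefin plane and oxygen is delivered to the face of the C3 hydroxyl (threo), which should set C4 and C5; the other olefins are electron-poor or deactivated.

Step 21
Reactants: 34 epoxy chlorohydrin
Product: 35 open-chain bis-epoxide diene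
Conditions: DBU (1.5 equiv), CH2Cl2, rt
Reagents that add atoms: none
Why: Intramolecular Williamson closure with inversion at C2 converts the syn chlorohydrin into the cis-2,3-epoxide; the aprotic amine base avoids Payne rearrangement and solvolysis.

Step 22
Reactants: 35 bis-epoxide diene
Product: 36 ten-membered carbocycle (C1=C10 with C2 and C9 cis; C14H2OPMB)
Conditions: second-generation Hoveyda–Grubbs catalyst RuCl2(H2IMes)(=CH–C6H4-2-OiPr) (20 mol%, portions), toluene (1 mM), 80 °C, argon sparge
Reagents that add atoms: none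
Why: Ring-closing metathesis between the vinyl epoxide and the 1,1-disubstituted olefin; with the cis 4,5-epoxide and the trans lactone in the ring the new trisubstituted olefin is expected ring-cis.

Step 23
Reactants: 36 macrocyclic PMB ether
Product: 37 C14 allylic alcohol
Conditions: DDQ (2 equiv), CH2Cl2/pH 7 buffer, rt
Reagents that add atoms: none
Why: Oxidative cleavage of the PMB ether under neutral conditions that epoxides, esters and the methylene lactone tolerate.

Step 24
Reactants: 37 C14 allylic alcohol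
Product: 38 C14 enal
Conditions: MnO2, CH2Cl2, rt
Reagents that add atoms: none
Why: Selective allylic oxidation; C8 is already acylated, so no lactol or second lactone can form with C14.

Step 25
Reactants: 38 C14 enal
Product: 39 target
Conditions: NaClO2, NaH2PO4, 2-methyl-2-butene, t-BuOH/H2O, 0 °C → rt
Reagents that add atoms: sodium chlorite, [Na+].[O-]Cl=O
Why: Pinnick oxidation converts the enal to the acid under weakly acidic conditions with a hypochlorite scavenger, compatible with the epoxides and the electron-poor olefins.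

**Compound list**
1 | prop-2-yn-1-ol | C#CCO | starting material
2 | bromomagnesium (Z)-3-(bromomagnesio)-2-methylprop-2-en-1-olate | Br[Mg]OC/C(C)=C\[Mg]Br | intermediate
3 | (Z)-3-iodo-2-methylprop-2-en-1-ol | OC/C(C)=C\I | intermediate
4 | (Z)-tert-butyl[(3-iodo-2-methylprop-2-en-1-yl)oxy]diphenylsilane | CC(C)(C)[Si](OC/C(C)=C\I)(c1ccccc1)c1ccccc1 | intermediate
5 | 2-vinyloxirane (racemic) | C=CC1CO1 | starting material
6 | (3,4-dimethoxyphenyl)methanol | COc1ccc(CO)cc1OC | starting material
7 | (S)-2-[(3,4-dimethoxybenzyl)oxy]but-3-en-1-ol | C=C[C@H](OCc1ccc(OC)c(OC)c1)CO | intermediate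
8 | (2S,3E,5Z)-7-[(tert-butyldiphenylsilyl)oxy]-2-[(3,4-dimethoxybenzyl)oxy]-6-methylhepta-3,5-dien-1-ol | OC[C@@H](OCc1ccc(OC)c(OC)c1)/C=C/C=C(C)\CO[Si](c1ccccc1)(c1ccccc1)C(C)(C)C | intermediate
9 | Meldrum's acid (2,2-dimethyl-1,3-dioxane-4,6-dione) | CC1(C)OC(=O)CC(=O)O1 | starting material
10 | hydrogen malonate of 8 (malonic half ester at O9) | OC(=O)CC(=O)OC[C@@H](OCc1ccc(OC)c(OC)c1)/C=C/C=C(C)\CO[Si](c1ccccc1)(c1ccccc1)C(C)(C)C | intermediate
11 | cis-fused bis-lactone: γ-lactone (C12, O–C6) and δ-lactone (tether, O9) sharing C11–C7; H6/H7 trans; 8-O-DMPM; C6 bears the (Z)-2-methyl-3-(TBDPS-oxy)prop-1-enyl group | O=C1O[C@H](/C=C(C)\CO[Si](c2ccccc2)(c3ccccc3)C(C)(C)C)[C@H]4[C@H](OCc5ccc(OC)c(OC)c5)COC(=O)[C@@H]14 | intermediate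
12 | α-carboxy-γ-lactone with free C9 hydroxyl (C11 epimers) | O=C1O[C@H](/C=C(C)\CO[Si](c2ccccc2)(c3ccccc3)C(C)(C)C)[C@@H]([C@H](OCc4ccc(OC)c(OC)c4)CO)C1C(=O)O | intermediate
13 | α-methylene-γ-lactone, C9 primary alcohol, 8-O-DMPM, 3-O-TBDPS | C=C1C(=O)O[C@H](/C=C(C)\CO[Si](c2ccccc2)(c3ccccc3)C(C)(C)C)[C@H]1[C@H](OCc4ccc(OC)c(OC)c4)CO | intermediate
14 | C9 aldehyde of 13 | C=C1C(=O)O[C@H](/C=C(C)\CO[Si](c2ccccc2)(c3ccccc3)C(C)(C)C)[C@H]1[C@H](OCc4ccc(OC)c(OC)c4)C=O | intermediate
15 | 2,3-dibromoprop-1-ene | C=C(Br)CBr | starting material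
16 | (4-methoxyphenyl)methanol | COc1ccc(CO)cc1 | starting material
17 | 2-bromo-3-[(4-methoxybenzyl)oxy]prop-1-ene | C=C(Br)COCc1ccc(OC)cc1 | intermediate
18 | {3-[(4-methoxybenzyl)oxy]prop-1-en-2-yl}lithium | [Li]C(=C)COCc1ccc(OC)cc1 | intermediate
19 | {3-[(4-methoxybenzyl)oxy]prop-1-en-2-yl}magnesium bromide | Br[Mg]C(=C)COCc1ccc(OC)cc1 | intermediate
20 | C9 alcohol (8,9-syn), C10 as 2-(PMB-oxymethyl)vinyl | C=C1C(=O)O[C@H](/C=C(C)\CO[Si](c2ccccc2)(c3ccccc3)C(C)(C)C)[C@H]1[C@H](OCc4ccc(OC)c(OC)c4)[C@@H](O)C(=C)COCc5ccc(OC)cc5 | intermediate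
21 | C9 acetate of 20 | C=C1C(=O)O[C@H](/C=C(C)\CO[Si](c2ccccc2)(c3ccccc3)C(C)(C)C)[C@H]1[C@H](OCc4ccc(OC)c(OC)c4)[C@@H](OC(C)=O)C(=C)COCc5ccc(OC)cc5 | intermediate
22 | C8 alcohol (DMPM removed) | C=C1C(=O)O[C@H](/C=C(C)\CO[Si](c2ccccc2)(c3ccccc3)C(C)(C)C)[C@H]1[C@H](O)[C@@H](OC(C)=O)C(=C)COCc4ccc(OC)cc4 | intermediate
23 | angelic acid, (Z)-2-methylbut-2-enoic acid | C/C=C(/C)C(=O)O | starting material
24 | (Z)-2-methylbut-2-en-1-ol | C/C=C(/C)CO | intermediate
25 | [(2S,3R)-2,3-dimethyloxiran-2-yl]methanol | OC[C@]1(C)O[C@@H]1C | intermediate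
26 | (2R,3R)-2,3-dimethyloxirane-2-carboxylic acid | OC(=O)[C@]1(C)O[C@@H]1C | intermediate
27 | mixed anhydride of 26 with 2,4,6-trichlorobenzoic acid | O=C(OC(=O)c1c(Cl)cc(Cl)cc1Cl)[C@]1(C)O[C@@H]1C | intermediate
28 | C8 epoxyangelate, 9-OAc, 3-O-TBDPS, 14-O-PMB | C=C1C(=O)O[C@H](/C=C(C)\CO[Si](c2ccccc2)(c3ccccc3)C(C)(C)C)[C@H]1[C@H](OC(=O)[C@]4(C)O[C@@H]4C)[C@@H](OC(C)=O)C(=C)COCc5ccc(OC)cc5 | intermediate
29 | C3 allylic alcohol | C=C1C(=O)O[C@H](/C=C(C)\CO)[C@H]1[C@H](OC(=O)[C@]2(C)O[C@@H]2C)[C@@H](OC(C)=O)C(=C)COCc3ccc(OC)cc3 | intermediate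
30 | (Z)-enal (C3 aldehyde) | C=C1C(=O)O[C@H](/C=C(C)\C=O)[C@H]1[C@H](OC(=O)[C@]2(C)O[C@@H]2C)[C@@H](OC(C)=O)C(=C)COCc3ccc(OC)cc3 | intermediate
31 | allyl chloride | C=CCCl | starting material
32 | (Z)-(3-chloroallyl)diisopinocampheylborane (Ipc from (−)-α-pinene) | Cl/C=C\CB([C@H]1C[C@H]2C[C@@H]([C@@H]1C)C2(C)C)[C@H]1C[C@H]2C[C@@H]([C@@H]1C)C2(C)C | intermediate
33 | syn chlorohydrin (C3–OH, C2–Cl, C1 vinyl) | C=C1C(=O)O[C@H](/C=C(C)\[C@H](O)[C@@H](Cl)C=C)[C@H]1[C@H](OC(=O)[C@]2(C)O[C@@H]2C)[C@@H](OC(C)=O)C(=C)COCc3ccc(OC)cc3 | intermediate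
34 | 4,5-epoxy chlorohydrin | C=C1C(=O)O[C@H]([C@H]2O[C@@]2(C)[C@H](O)[C@@H](Cl)C=C)[C@H]1[C@H](OC(=O)[C@]3(C)O[C@@H]3C)[C@@H](OC(C)=O)C(=C)COCc4ccc(OC)cc4 | intermediate
35 | open-chain 2,3:4,5-bis-epoxide diene | C=C1C(=O)O[C@H]([C@H]2O[C@@]2(C)[C@@H]3O[C@@H]3C=C)[C@H]1[C@H](OC(=O)[C@]4(C)O[C@@H]4C)[C@@H](OC(C)=O)C(=C)COCc5ccc(OC)cc5 | intermediate
36 | ten-membered carbocycle, 14-O-PMB | C=C1C(=O)O[C@H]2[C@H]1[C@H](OC(=O)[C@]3(C)O[C@@H]3C)[C@@H](OC(C)=O)/C(COCc4ccc(OC)cc4)=C\[C@H]5O[C@H]5[C@]6(C)O[C@H]26 | intermediate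
37 | C14 allylic alcohol | C=C1C(=O)O[C@H]2[C@H]1[C@H](OC(=O)[C@]3(C)O[C@@H]3C)[C@@H](OC(C)=O)/C(CO)=C\[C@H]4O[C@H]4[C@]5(C)O[C@H]25 | intermediate
38 | C14 enal | C=C1C(=O)O[C@H]2[C@H]1[C@H](OC(=O)[C@]3(C)O[C@@H]3C)[C@@H](OC(C)=O)/C(C=O)=C\[C@H]4O[C@H]4[C@]5(C)O[C@H]25 | intermediate
39 | target | C=C1C(=O)O[C@H]2[C@H]1[C@H](OC(=O)[C@]1(C)O[C@@H]1C)[C@@H](OC(C)=O)/C(C(=O)O)=C\[C@H]1O[C@H]1[C@]1(C)O[C@H]21 | target

**Totals**
Total step count: 25. Longest linear sequence: 20 steps (steps 1, 2, 4–8, 10–12, 16–25).

**Steps most likely to fail**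

1. Step 6 (Proposed new method). The ester tether must reach the cyclisation geometry through its less populated rotamer, so the 6-exo closure may be slow and intermolecular radical coupling may take over. Facial selectivity at C7 may be poor, and the acidic C11–H of the product may be oxidised further. Fallback (known chemistry, the intermolecular manganese carbolactonisation of 1,3-dienes with malonic acid): it sets out from 8. Acetylation of the primary hydroxyl (Ac2O, pyridine) should give the acetate F1. Malonic acid, Mn(OAc)3·2H2O and KOAc in AcOH at 25 °C should annulate the diene (radical attack at C7, carboxylate closure at C6, trans lactone) to the α-carboxy lactone acetate F2, whose C6/C7 diastereomers relative to C8 have to be separated. LiOH followed by HCl then removes the acetate and brings the route back at 12, which the formaldehyde stage of step 7 converts to 13.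

2. Step 22. Ring closure to a ten-membered ring at a hindered 1,1-disubstituted olefin may be slower than oligomerisation or catalyst decay, and the rigid bis-epoxide may disfavour the reactive conformation. Fallback: close the ring before either epoxide exists. It sets out from 33. Ring-closing metathesis of the more flexible chlorohydrin under the conditions of step 22 should give the macrocyclic chlorohydrin F3. Hydroxyl-directed epoxidation with mCPBA should give the macrocyclic epoxy chlorohydrin F4, and DBU closes the 2,3-epoxide, coming back to the route at 36.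

3. Step 10. The organometallic reagent may attack the methylene lactone, the aldehyde may epimerise at C8, or chelation control may be lost and give the C9 epimer. Fallback: it sets out from 14 and 17. A Nozaki–Hiyama–Kishi coupling (CrCl2, NiCl2 cat., DMF), chemoselective for the aldehyde, should give mainly the C9-epimeric alcohol F5 (non-chelation mode). Dess–Martin oxidation gives the enone F6, and Corey–Bakshi–Shibata reduction ((S)-Me-CBS oxazaborolidine, BH3·SMe2, THF, −40 °C; the antipode if the sense is opposite) sets C9 by reagent control, coming back to the route at 20.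

**Further compounds**
F1 | step 6 | (2S,3E,5Z)-7-(TBDPS-oxy)-2-(DMPM-oxy)-6-methylhepta-3,5-dien-1-yl acetate | CC(=O)OC[C@@H](OCc1ccc(OC)c(OC)c1)/C=C/C=C(C)\CO[Si](c1ccccc1)(c1ccccc1)C(C)(C)C
F2 | step 6 | α-carboxy-γ-lactone with C9 acetate (C11 epimers) | O=C1O[C@H](/C=C(C)\CO[Si](c2ccccc2)(c3ccccc3)C(C)(C)C)[C@@H]([C@H](OCc4ccc(OC)c(OC)c4)COC(C)=O)C1C(=O)O
F3 | step 22 | macrocyclic chlorohydrin (C1=C10 and Z C4=C5 in the ring, C2–Cl, C3–OH) | C=C1C(=O)O[C@H]2[C@H]1[C@H](OC(=O)[C@]3(C)O[C@@H]3C)[C@@H](OC(C)=O)/C(COCc4ccc(OC)cc4)=C\[C@H](Cl)[C@@H](O)/C(C)=C\2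
F4 | step 22 | macrocyclic 4,5-epoxy chlorohydrin | C=C1C(=O)O[C@H]2[C@H]1[C@H](OC(=O)[C@]3(C)O[C@@H]3C)[C@@H](OC(C)=O)/C(COCc4ccc(OC)cc4)=C\[C@H](Cl)[C@@H](O)[C@]5(C)O[C@H]25
F5 | step 10 | C9 epimer of 20 | C=C1C(=O)O[C@H](/C=C(C)\CO[Si](c2ccccc2)(c3ccccc3)C(C)(C)C)[C@H]1[C@H](OCc4ccc(OC)c(OC)c4)[C@H](O)C(=C)COCc5ccc(OC)cc5
F6 | step 10 | C9 enone | C=C1C(=O)O[C@H](/C=C(C)\CO[Si](c2ccccc2)(c3ccccc3)C(C)(C)C)[C@H]1[C@H](OCc4ccc(OC)c(OC)c4)C(=O)C(=C)COCc5ccc(OC)cc5
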